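Target that takes one partner apiece cannot use up a substrate charge of 0.25 M when the partner charge, 0.237 M, is smaller; by charge, partner is the limiting reagent. Yet the dawn run shows 0.7 % substrate beside 54.1 % target at 2.50 h.

| flask | substrate | partner | free catalyst | remark | time |
|---|---|---|---|---|---|
| midnight | 0.25 M (fed, over 8.0 min) | 0.237 M | 16 mM | the very flask that is asked about, followed so far |  |
| dawn | 0.25 M (fed, over 8.0 min) | 0.237 M | 32 mM | run made earlier |  |
| flask | 0.25 M (fed, over 8.0 min) | 0.237 M | 16 mM |  | 2.5 h |

midnight run (percent of the substrate charged)

| time / min | substrate / % | target / % |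
|---|---|---|
| 1.33 | 15.9 | 0.1 |
| 2.50 | 28.5 | 1.1 |
| 4.00 | 41.6 | 1.9 |
| 6.00 | 55.3 | 5.0 |
| 10.0 | 48.6 | 12.8 |
| 20.0 | 20.1 | 23.7 |

dawn run (percent of the substrate charged)

| time / h | substrate / % | target / % |
|---|---|---|
| 0.167 | 42.9 | 22.3 |
| 0.500 | 4.9 | 49.7 |
| 0.833 | 0.2 | 53.5 |
| 1.33 | 0 | 53.3 |
| 2.00 | 0.3 | 54.7 |
| 2.50 | 0.7 | 54.1 |

(each reading ± 0.5 percentage points)

- the reaction counts as stopped when no species that holds the substrate changes by six tenths of a point or more over the second half of the time
- percentages count the whole charge, also what has not yet gone in

- which holds at 2.5 h: what has brought the reaction to rest, or that it has not come to rest (it is still moving / all of the substrate has reacted / the partner has run out first / no working catalyst is left / forward and back rates have come level)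
- share of the substrate used up at 2.5 h
- target at 2.5 h, in percent of the substrate charged

The reckoning clears this up. Each point of target costs the partner, counted in points of its own charge, the partner cost of target 1.05. The target in the dawn run has therefore drawn 56.8 % of the partner charge. Meanwhile 45.2 % of the substrate stands in neither column of the dawn run. If that missing part took no partner, the dawn substrate reached 0.7 % with partner to spare.

The forecast for the midnight flask at 2.5 h reads: all of the substrate has reacted, conversion 99.8 %, target 38 %. Its ground for the partner is “Dawn consumed all its substrate despite the partner being slightly short, so the partner does not limit.” The balance reckoned here on that target leaves 60.1 % of the partner. One partner held per catalyst would take a further 6.75 %, leaving 53.3 %.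

The midnight flask gives at 2.5 h: all of the substrate has reacted, conversion >99.9 %, target 39.4 %.

    2 substrate → self-condensation product (k = 0.00600 M⁻¹ s⁻¹)
    catalyst intermediate D ⇌ free catalyst + target (K = 0.760 M, k = 0.0300 s⁻¹)
    catalyst intermediate A → catalyst intermediate B (k = 1.70 s⁻¹)
    partner + free catalyst → catalyst intermediate A (k = 0.0490 M⁻¹ s⁻¹)
    catalyst intermediate C ⇌ catalyst intermediate D (K = 6.80, k = 0.0420 s⁻¹)
    2 catalyst intermediate A ⇌ resting dimer (K = 190 M⁻¹, k = 0.0990 M⁻¹ s⁻¹)
    substrate + catalyst intermediate B ⇌ catalyst intermediate C (K = 6.50 M⁻¹, k = 0.140 M⁻¹ s⁻¹)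

In the midnight flask, unbound partner stands at 52 % of its charge at 2.50 h, while catalyst intermediate B, which carries one partner by the scheme, makes up >99.9 % of the catalyst. The balance, with cost 1.05 and catalyst share 6.75 %, gives 51.9 %. For the neighbouring flask with 0.0064 M free catalyst and target 23.8 %, the same balance gives 72.3 %, and that flask holds 72 % of its partner unbound.

The runs come from a simulation for an exercise.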